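**Plan**
1. Ring C is cut at C2–C3 and at O1–C8a. This gives 4-methoxybenzaldehyde (its C=O becomes C2–O1) and the four-carbon unit C3–C4–C4a–C8a. C4–C4a is then cut back to a ring A vinyl anion and an acetyl donor.
2. Enabling feature: the C5 and C8 methoxy groups of ring A stand para to each other on either side of the fusion bond C4a–C8a. Ring A can therefore be held as a p-quinone bis(dimethyl ketal), in which C4a=C8a is a plain alkene and, with a C4 enol silane, part of a real 2-silyloxy-1,3-diene C3=C4–C4a=C8a.
3. Forward: the ring A carbocycle is present from the start as 1,2,3,4-tetramethoxybenzene. It is brominated, dearomatised at the anode, acetylated through the vinyllithium and O-silylated.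
4. Ring C arises last, in one catalytic asymmetric hetero-Diels–Alder reaction with the aldehyde. The two surplus methoxy groups at C5 and C8 then leave as Et3SiOMe and MeOH, and ring A regains aromaticity with all four methoxy groups in place.
5. Stereochemistry: C2 is the only stereocentre and is set by the chiral trivalent chromium catalyst in the cycloaddition. No base meets the flavanone afterwards, so ring opening to the chalcone cannot scramble it.

Key step: step 5

Remark: flavanone numbering (O1, C2, C3, C4, C4a, C5 to C8, C8a) is used for the ring atoms of all intermediates. H2L = (1S,2R)-1-{[3-(1-adamantyl)-2-hydroxy-5-methylbenzylidene]amino}indan-2-ol.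
Assumption: the sense of induction of Cr(L)SbF6 is extrapolated from simple aldehydes and oxygenated dienes. There the (1R,2S) ligand gives the (R) carbinol carbon with the same priority pattern (O > aldehyde residue > ring CH2), so the (1S,2R) ligand is chosen for (2S). Both antipodes are available.
Assumption: 1,2,3,4-tetramethoxybenzene is taken as a catalogue chemical.

**Step 1**
Reactants: 1 1,2,3,4-tetramethoxybenzene
Product: 2 1-bromo-2,3,4,5-tetramethoxybenzene
Conditions: NBS (1.0 equiv), MeCN, 0 °C to rt
Reagents that add atoms: N-bromosuccinimide, O=C1CCC(=O)N1Br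
Why: Electrophilic aromatic bromination; the two free positions of 1 are equivalent by symmetry and strongly activated, so one equivalent of NBS in a polar solvent should stop at the monobromide.

**Step 2**
Reactants: 2 1-bromo-2,3,4,5-tetramethoxybenzene
Product: 3 1-bromo-3,3,4,5,6,6-hexamethoxycyclohexa-1,4-diene (bromoquinone bisketal)
Conditions: Pt anode, Pt cathode, undivided cell, constant current, KOH (1%), MeOH, 0 °C
Reagents that add atoms: methanol, CO
Why: Anodic two-electron bis-methoxylation of a 1,4-dimethoxyarene (quinone bisketal synthesis); the oxidised arene should take up methoxide at the only para-related pair of methoxy-bearing carbons (future C5 and C8), and bromo-1,4-dimethoxyarenes are a standard substrate class for this electrolysis.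

**Step 3**
Reactants: 3 1-bromo-3,3,4,5,6,6-hexamethoxycyclohexa-1,4-diene; 4 N-methoxy-N-methylacetamide
Product: 6 1-(3,3,4,5,6,6-hexamethoxycyclohexa-1,4-dien-1-yl)ethan-1-one (acetylquinone bisketal), via vinyllithium 5 (not isolated)
Conditions: n-BuLi (1.05 equiv), THF, −78 °C; then 4, −78 to −40 °C; cold pH 7 phosphate buffer
Reagents that add atoms: none
Why: Bromine–lithium exchange of a bromoquinone bisketal gives a vinyllithium that holds at low temperature because loss of LiOMe would need a six-membered cyclic allene, and acylation by an N-methoxy-N-methylamide stops at the ketone through the chelated tetrahedral adduct.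

**Step 4**
Reactants: 6 1-(3,3,4,5,6,6-hexamethoxycyclohexa-1,4-dien-1-yl)ethan-1-one
Product: 8 triethyl{[1-(3,3,4,5,6,6-hexamethoxycyclohexa-1,4-dien-1-yl)ethenyl]oxy}silane, via lithium dienolate 7 (not isolated)
Conditions: Et3SiCl (1.5 equiv) present from the start, LiN(SiMe3)2 (1.2 equiv), THF, −78 °C; pentane, cold aq NaHCO3; filtration through Et3N-deactivated silica
Reagents that add atoms: chlorotriethylsilane, CC[Si](Cl)(CC)CC
Why: Kinetic deprotonation of the methyl ketone at its only enolisable position with in situ O-silylation (silyl enol ether formation) keeps the free dienolate concentration low, so Michael self-addition at C8a should not compete.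

**Step 5**
Reactants: 8 triethyl{[1-(3,3,4,5,6,6-hexamethoxycyclohexa-1,4-dien-1-yl)ethenyl]oxy}silane; 9 4-methoxybenzaldehyde
Product: 12 (2S)-5,6,7,8,4'-pentamethoxyflavanone, via cycloadduct 10 (not isolated), via dienone 11 (not isolated)
Conditions: Cr(L)SbF6 (10 mol %), 4 Å MS, 9 (3 equiv, neat), rt; then CH2Cl2, CF3CO2H (10 mol %), −20 °C
Reagents that add atoms: none
Why: Proposed new method: the Lewis-acidic trivalent chromium centre of Cr(L)SbF6 binds the aldehyde oxygen of 9 and the 2-silyloxydiene C3=C4–C4a=C8a of 8 adds across the C=O in an asynchronous normal-demand [4+2] cycloaddition, C3 to the carbonyl carbon (C2–C3) and the carbonyl oxygen to C8a (O1–C8a), to give 10; catalytic acid then ionises the C5 ketal with the push of the C4 enol silane (loss of Et3SiOMe, 11) and the C8 ketal, whose cation is the C8a-protonated arene and sheds that proton (loss of MeOH), so ring A rearomatises to 12. The closest known reaction type is the hetero-Diels–Alder reaction of monooxygenated 2-triethylsilyloxy-1,3-dienes with unactivated aldehydes under tridentate Schiff-base chromium catalysts, joined to the known acid-induced aromatisation of quinone bisketals that have taken up a nucleophile; what is new is a diene built into a quinone bisketal. Ring C is closed by the intermolecular [4+2] cycloaddition itself, and a stepwise course (Mukaiyama aldol, then 6-endo-trig oxa-Michael addition to the silylated enone) would converge on the same product; ring A is not closed, only aromatised. C2 is controlled by the catalyst, which should shield the Re face of the bound aldehyde so that C3 attacks the Si face, whereas C8a (endo approach, H2 and H8a cis) is transient and is erased on aromatisation, so endo/exo selectivity does not matter. Regioselectivity is secured by the silyloxy group at C4, which makes C3 the nucleophilic terminus, periselectivity by the sp3 carbons C5 and C8, which leave only one conjugated diene in 8, and the correct methoxy groups leave because only C5 and C8 carry two. The medium stays free of base, so neither retro-aldol cleavage nor retro-oxa-Michael opening of the flavanone should erode C2.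

**Compound list**
1 | 1,2,3,4-tetramethoxybenzene | COc1ccc(OC)c(OC)c1OC | starting material
2 | 1-bromo-2,3,4,5-tetramethoxybenzene | COc1cc(Br)c(OC)c(OC)c1OC | intermediate
3 | 1-bromo-3,3,4,5,6,6-hexamethoxycyclohexa-1,4-diene | BrC1=CC(OC)(OC)C(OC)=C(OC)C1(OC)OC | intermediate
4 | N-methoxy-N-methylacetamide | CC(=O)N(C)OC | starting material
5 | (3,3,4,5,6,6-hexamethoxycyclohexa-1,4-dien-1-yl)lithium | [Li]C1=CC(OC)(OC)C(OC)=C(OC)C1(OC)OC | intermediate
6 | 1-(3,3,4,5,6,6-hexamethoxycyclohexa-1,4-dien-1-yl)ethan-1-one | CC(=O)C1=CC(OC)(OC)C(OC)=C(OC)C1(OC)OC | intermediate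
7 | lithium 1-(3,3,4,5,6,6-hexamethoxycyclohexa-1,4-dien-1-yl)ethen-1-olate | [Li]OC(=C)C1=CC(OC)(OC)C(OC)=C(OC)C1(OC)OC | intermediate
8 | triethyl{[1-(3,3,4,5,6,6-hexamethoxycyclohexa-1,4-dien-1-yl)ethenyl]oxy}silane | C=C(O[Si](CC)(CC)CC)C1=CC(OC)(OC)C(OC)=C(OC)C1(OC)OC | intermediate
9 | 4-methoxybenzaldehyde | COc1ccc(C=O)cc1 | starting material
10 | (2S,8aR)-5,5,6,7,8,8-hexamethoxy-2-(4-methoxyphenyl)-4-(triethylsilyloxy)-3,5,8,8a-tetrahydro-2H-chromene | COc1ccc([C@@H]2CC(O[Si](CC)(CC)CC)=C3[C@@H](O2)C(OC)(OC)C(OC)=C(OC)C3(OC)OC)cc1 | intermediate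
11 | (2S,8aR)-5,6,7,8,8-pentamethoxy-2-(4-methoxyphenyl)-2,3,8,8a-tetrahydro-4H-chromen-4-one | COc1ccc([C@@H]2CC(=O)C3=C(OC)C(OC)=C(OC)C(OC)(OC)[C@@H]3O2)cc1 | intermediate
12 | (2S)-5,6,7,8,4'-pentamethoxyflavanone | COc1ccc([C@@H]2CC(=O)c3c(OC)c(OC)c(OC)c(OC)c3O2)cc1 | target

Total step count: 5. Longest linear sequence: 5 (1 to 12).

**Steps most likely to fail**

Step 5 (Proposed new method).
- What may go wrong: the electron-rich aldehyde may add too slowly to the hindered diene. The ketals may ionise early on the Lewis acid, with oligomerisation through the enol silane. Facial selectivity may be insufficient.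
- Fallback, known chemistry only: it sets out from 2, comes back at 12, and gives up the cycloaddition.
  - Hydroxylation of 2 (Pd2(dba)3, t-BuXPhos, KOH, dioxane–water, 100 °C) would give 2,3,4,5-tetramethoxyphenol F1.
  - Friedel–Crafts C-acetylation at its only free ring position (AcOH, BF3·OEt2, 90 °C) would give 1-(2-hydroxy-3,4,5,6-tetramethoxyphenyl)ethan-1-one F2.
  - Claisen–Schmidt condensation with 9 (KOH, EtOH, rt) would give (E)-1-(2-hydroxy-3,4,5,6-tetramethoxyphenyl)-3-(4-methoxyphenyl)prop-2-en-1-one F3.
  - Oxa-Michael cyclisation (NaOAc, EtOH, reflux) would give rac-5,6,7,8,4'-pentamethoxyflavanone F4.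
  - Kinetic resolution follows by asymmetric transfer hydrogenation (RhCl[(R,R)-TsDPEN](C5Me5), HCO2H–Et3N, EtOAc, rt). It should reduce the matched (2R) enantiomer to the cis alcohol (2R,4R)-5,6,7,8-tetramethoxy-2-(4-methoxyphenyl)chroman-4-ol F5 and leave the (2S) ketone 12, which is separated by chromatography.

Step 4.
- What may go wrong: the dienolate or the amide base may add to C8a of the enone with loss of methanol (premature aromatisation). The enol silane may hydrolyse during isolation.
- Fallback: it sets out from 3, bypasses ketone 6 and its enolisation, and comes back at 12.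
  - Stille coupling of 3 with tributyl(1-ethoxyvinyl)stannane (Pd(PPh3)4, toluene, 90 °C) would install the oxygenated diene directly as 1-(1-ethoxyethenyl)-3,3,4,5,6,6-hexamethoxycyclohexa-1,4-diene F6.
  - Cycloaddition with 9 under the catalyst of step 5 would give (2S,8aR)-4-ethoxy-5,5,6,7,8,8-hexamethoxy-2-(4-methoxyphenyl)-3,5,8,8a-tetrahydro-2H-chromene F7.
  - Aqueous oxalic acid in THF at 0 °C would hydrolyse the enol ether and aromatise ring A to 12.

Step 3.
- What may go wrong: the liberated N,O-dimethylhydroxylamine may add to C8a of the new enone during the quench, followed by aromatisation. The vinyllithium may decay on warming.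
- Fallback: it sets out from 3 (through 5), comes back at 6, and separates C–C bond formation from the adjustment of oxidation level.
  - 5 is trapped with acetaldehyde at −78 °C to give rac-1-(3,3,4,5,6,6-hexamethoxycyclohexa-1,4-dien-1-yl)ethan-1-ol F8. No enone and no nucleophilic amine are present at that stage.
  - The allylic alcohol is then oxidised under neutral conditions (MnO2, CH2Cl2, rt) to 6.

**Further compounds**
F1 | step 5 | 2,3,4,5-tetramethoxyphenol | COc1cc(O)c(OC)c(OC)c1OC
F2 | step 5 | 1-(2-hydroxy-3,4,5,6-tetramethoxyphenyl)ethan-1-one | CC(=O)c1c(O)c(OC)c(OC)c(OC)c1OC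
F3 | step 5 | (E)-1-(2-hydroxy-3,4,5,6-tetramethoxyphenyl)-3-(4-methoxyphenyl)prop-2-en-1-one | COc1ccc(/C=C/C(=O)c2c(O)c(OC)c(OC)c(OC)c2OC)cc1
F4 | step 5 | rac-5,6,7,8,4'-pentamethoxyflavanone | COc1ccc(C2CC(=O)c3c(OC)c(OC)c(OC)c(OC)c3O2)cc1
F5 | step 5 | (2R,4R)-5,6,7,8-tetramethoxy-2-(4-methoxyphenyl)chroman-4-ol | COc1ccc([C@H]2C[C@@H](O)c3c(OC)c(OC)c(OC)c(OC)c3O2)cc1
F6 | step 4 | 1-(1-ethoxyethenyl)-3,3,4,5,6,6-hexamethoxycyclohexa-1,4-diene | C=C(OCC)C1=CC(OC)(OC)C(OC)=C(OC)C1(OC)OC
F7 | step 4 | (2S,8aR)-4-ethoxy-5,5,6,7,8,8-hexamethoxy-2-(4-methoxyphenyl)-3,5,8,8a-tetrahydro-2H-chromene | COc1ccc([C@@H]2CC(OCC)=C3[C@@H](O2)C(OC)(OC)C(OC)=C(OC)C3(OC)OC)cc1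
F8 | step 3 | rac-1-(3,3,4,5,6,6-hexamethoxycyclohexa-1,4-dien-1-yl)ethan-1-ol | CC(O)C1=CC(OC)(OC)C(OC)=C(OC)C1(OC)OC
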